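**Retrosynthetic overview**

1. The target is reached by global fluoride deprotection after a Steglich ester union of acid fragment A (ring A, bis-silyl ether) with the primary alcohol of lactone diol fragment B (rings B and C). The two CH–iPr centres have opposite absolute configuration, so A is made from (R)-cryptone and B from (S)-cryptone.
2. Ring C is opened at the Cα–CH2 bond: a nickel-electrocatalytic decarboxylative ring closure joins an O-acylglycolic N-acyloxyphthalimide on C6 to a (Z)-α-iodoacrylate on C5, with loss of CO2 and phthalimide.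
3. Enabling feature: in ring C the CH2 sits between the lactone oxygen and the vinylic Cα that carries CO2H. The CH2 can therefore be an α-acyloxy radical (from a glycolate carboxyl) and Cα an alkenyl iodide α to a carboxyl (from C5–CHO by iodo-Wittig), while the cis C5/C6 fusion on ring B holds both arms on one face.
4. Ring B stereocentres: enone–allene [2+2] on (S)-cryptone (C5/C6 cis, anti to iPr), convex-face hydroxymethylation of C1, then two ozonolyses cut the temporary cyclobutane into C6–CO2H and C5–CHO.
5. Fragment A: (R)-cryptone, conjugate vinylation/enol triflate, iodo-Wittig, twofold Stille hydroxymethylation. Ring order: rings A and B (aldol condensations), temporary cyclobutane on ring B, then ring C (key step).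

Key step: step 20

Labels: ring A = cyclohexene of the acyl half (C1′ carries CH2OH, C6′ = CH, C5′ carries the acrylate arm, C4′ carries iPr). Ring B = cyclohexane (C1 = C(OH)CH2O, C4 = CH–iPr, C5 carries the alkenyl arm, C6 the lactone carbonyl). Ring C = seven-membered lactone containing Cβ(H)=Cα(CO2H)–CH2–O. On ring B, β is the isopropyl face and α the opposite face.

Assumption (chemistry): the (S)-configured 2-(methoxydiphenylmethyl)pyrrolidine is taken to give the (S)-keto aldehyde and the (R)-catalyst the (R)-keto aldehyde (enamine attacked anti to the shielding group); if the sense were opposite, the catalyst enantiomers are exchanged.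

**Route**

Step 1
Reactants: 1 2-(trimethylsilyl)ethan-1-ol; 2 bromoacetyl bromide
Product: 3 2-(trimethylsilyl)ethyl bromoacetate
Conditions: pyridine, CH2Cl2, 0 °C → rt
Reagents that add atoms: none
Why: Acylation of the primary alcohol by the acid bromide (esterification with pyridine as acid scavenger) is fast and leaves the C–Br bond for the next step; no stereocentre is formed.

Step 2
Reactants: 3 2-(trimethylsilyl)ethyl bromoacetate
Product: 5 2-(trimethylsilyl)ethyl (triphenyl-λ5-phosphanylidene)acetate, via phosphonium bromide 4 (not isolated)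
Conditions: PPh3, toluene, rt; then 1 M NaOH, CH2Cl2/H2O, 0 °C
Reagents that add atoms: triphenylphosphine, c1ccc(cc1)P(c1ccccc1)c1ccccc1
Why: SN2 quaternisation of PPh3 by the α-bromo ester and deprotonation of the acidic phosphonium salt give the ester-stabilised Wittig ylide, and the silylethyl ester should survive the brief cold biphasic base treatment.

Step 3
Reactants: 6 N-hydroxyphthalimide; 2 bromoacetyl bromide
Product: 7 1,3-dioxo-1,3-dihydro-2H-isoindol-2-yl bromoacetate
Conditions: pyridine, CH2Cl2, 0 °C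
Reagents that add atoms: none
Why: O-Acylation of the acidic N–OH group by the acid bromide gives a redox-active N-acyloxyphthalimide that still carries an SN2-reactive α-bromide; no stereocentre is formed.

Step 4
Reactants: 8 3-methylbutanal; 9 but-3-en-2-one
Product: 11 (4R)-4-(propan-2-yl)cyclohex-2-en-1-one [(R)-cryptone], via keto aldehyde 10 (not isolated)
Conditions: (R)-2-(methoxydiphenylmethyl)pyrrolidine (5 mol%), ethyl 3,4-dihydroxybenzoate (20 mol%), neat, 4 °C; then KOH, Bu4NOH (cat.), Et2O/THF/H2O, reflux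
Reagents that add atoms: none
Why: Enamine-catalysed Michael addition of the aldehyde to the enone sets C4′, the bulky diaryl(methoxy)methyl group of the (R)-catalyst shielding one face of the E-enamine, and base-mediated intramolecular aldol condensation then closes ring A as the enone without touching that centre.

Step 5
Reactants: 11 (4R)-4-(propan-2-yl)cyclohex-2-en-1-one
Product: 13 (3R,4R)-3-ethenyl-4-(propan-2-yl)cyclohex-1-en-1-yl trifluoromethanesulfonate, via bromomagnesium enolate 12 (not isolated)
Conditions: CH2=CHMgBr, CuBr·SMe2 (10 mol%), THF, −78 °C; then N-(5-chloropyridin-2-yl)triflimide, −78 °C → rt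
Reagents that add atoms: vinylmagnesium bromide, C=C[Mg]Br; N-(5-chloropyridin-2-yl)-1,1,1-trifluoro-N-(trifluoromethanesulfonyl)methanesulfonamide, FC(F)(F)S(=O)(=O)N(c1ccc(Cl)cn1)S(=O)(=O)C(F)(F)F
Why: Copper-catalysed conjugate addition delivers the vinyl group to C5′ anti to the neighbouring isopropyl group (trans product, axial attack on the half-chair), and O-sulfonylation of the regiodefined magnesium enolate fixes the C1′=C6′ double bond as an enol triflate.

Step 6
Reactants: 13 (3R,4R)-3-ethenyl-4-(propan-2-yl)cyclohex-1-en-1-yl trifluoromethanesulfonate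
Product: 14 (3R,4R)-3-formyl-4-(propan-2-yl)cyclohex-1-en-1-yl trifluoromethanesulfonate
Conditions: OsO4 (2 mol%), NaIO4, 2,6-lutidine, dioxane/H2O, rt; crude used at once
Reagents that add atoms: sodium periodate, [Na+].[O-]I(=O)(=O)=O
Why: Johnson–Lemieux oxidation: OsO4 dihydroxylates the electron-rich terminal vinyl group much faster than the electron-poor enol triflate and periodate cleaves the diol, while the lutidine buffer should keep the doubly activated C5′–H from epimerising.

Step 7
Reactants: 14 (3R,4R)-3-formyl-4-(propan-2-yl)cyclohex-1-en-1-yl trifluoromethanesulfonate; 15 methyl (triphenyl-λ5-phosphanylidene)acetate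
Product: 17 methyl (2Z)-2-iodo-3-[(1R,6R)-6-(propan-2-yl)-3-(trifluoromethanesulfonyloxy)cyclohex-2-en-1-yl]prop-2-enoate, via iodo ylide 16 (not isolated)
Conditions: 15, NIS, CH2Cl2, −20 °C; then 14, −20 °C → rt
Reagents that add atoms: N-iodosuccinimide, O=C1CCC(=O)N1I
Why: Iodination of the stabilised ylide by NIS and Wittig olefination with the resulting α-iodo ylide should give mainly the alkene with the ester trans to ring A, i.e. the (Z)-α-iodoacrylate, as is usual for stabilised ylides, under conditions mild enough for the aldehyde.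

Step 8
Reactants: 17 methyl (2Z)-2-iodo-3-[(1R,6R)-6-(propan-2-yl)-3-(trifluoromethanesulfonyloxy)cyclohex-2-en-1-yl]prop-2-enoate
Product: 18 methyl (2E)-2-(hydroxymethyl)-3-[(1R,6R)-3-(hydroxymethyl)-6-(propan-2-yl)cyclohex-2-en-1-yl]prop-2-enoate
Conditions: Bu3SnCH2OH (3 equiv), Pd(PPh3)4 (10 mol%), LiCl, 1,4-dioxane, 90 °C
Reagents that add atoms: (tributylstannyl)methanol, OC[Sn](CCCC)(CCCC)CCCC
Why: Twofold Stille coupling: zerovalent palladium inserts into the alkenyl C–I and C–OTf bonds (LiCl assists the triflate), the α-oxygenated CH2OH group is transferred from tin in preference to butyl, and both sp2 centres react with retention, so the acrylate keeps its geometry (Z becomes E only through the priority rules).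

Step 9
Reactants: 18 methyl (2E)-2-(hydroxymethyl)-3-[(1R,6R)-3-(hydroxymethyl)-6-(propan-2-yl)cyclohex-2-en-1-yl]prop-2-enoate
Product: 19 methyl (2E)-2-{[(tert-butyldimethylsilyl)oxy]methyl}-3-[(1R,6R)-3-{[(tert-butyldimethylsilyl)oxy]methyl}-6-(propan-2-yl)cyclohex-2-en-1-yl]prop-2-enoate
Conditions: TBSCl, imidazole, DMF, rt
Reagents that add atoms: tert-butyldimethylsilyl chloride, CC(C)(C)[Si](C)(C)Cl
Why: Silylation of the two primary allylic alcohols (silyl ether formation) masks them for the fragment union and for the final fluoride step.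

Step 10
Reactants: 19 methyl (2E)-2-{[(tert-butyldimethylsilyl)oxy]methyl}-3-[(1R,6R)-3-{[(tert-butyldimethylsilyl)oxy]methyl}-6-(propan-2-yl)cyclohex-2-en-1-yl]prop-2-enoate
Product: 20 (2E)-2-{[(tert-butyldimethylsilyl)oxy]methyl}-3-[(1R,6R)-3-{[(tert-butyldimethylsilyl)oxy]methyl}-6-(propan-2-yl)cyclohex-2-en-1-yl]prop-2-enoic acid
Conditions: LiOH, THF/MeOH/H2O, rt; then 1 M HCl to pH 4, 0 °C
Reagents that add atoms: lithium hydroxide, [Li+].[OH-]
Why: Saponification of the methyl ester by hydroxide (acyl substitution) frees the acrylic acid while the silyl ethers are unaffected and C5′–H is not acidic enough to epimerise under these conditions.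

Step 11
Reactants: 8 3-methylbutanal; 9 but-3-en-2-one
Product: 22 (4S)-4-(propan-2-yl)cyclohex-2-en-1-one [(S)-cryptone], via keto aldehyde 21 (not isolated)
Conditions: (S)-2-(methoxydiphenylmethyl)pyrrolidine (5 mol%), ethyl 3,4-dihydroxybenzoate (20 mol%), neat, 4 °C; then KOH, Bu4NOH (cat.), Et2O/THF/H2O, reflux
Reagents that add atoms: none
Why: The same enamine Michael addition/aldol condensation as in step 4, but with the (S)-catalyst, sets C4 of ring B in the opposite absolute sense.

Step 12
Reactants: 22 (4S)-4-(propan-2-yl)cyclohex-2-en-1-one; 23 propadiene (allene)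
Product: 24 (1R,5S,6S)-8-methylidene-5-(propan-2-yl)bicyclo[4.2.0]octan-2-one
Conditions: allene (excess), hν (medium-pressure Hg lamp, Pyrex filter), THF, −78 °C
Reagents that add atoms: none
Why: Enone–allene [2+2] photocycloaddition (triplet enone, 1,4-diradical) is head-to-head, so the central allene carbon bonds to C6 and a CH2 to C5; the new C5 bond should form anti to the isopropyl group and the four-membered ring closes cis, which sets C5 and C6 (both new bonds α).

Step 13
Reactants: 24 (1R,5S,6S)-8-methylidene-5-(propan-2-yl)bicyclo[4.2.0]octan-2-one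
Product: 26 (1R,2R,5S,6S)-2-(hydroxymethyl)-8-methylidene-5-(propan-2-yl)bicyclo[4.2.0]octan-2-ol, via hydroxy silane 25 (not isolated)
Conditions: (iPrO)Me2SiCH2MgCl (from (iPrO)Me2SiCH2Cl and Mg), CeCl3, THF, −78 → 0 °C; then KF, KHCO3, 30% H2O2, THF/MeOH, rt
Reagents that add atoms: (isopropoxydimethylsilyl)methylmagnesium chloride, CC(C)O[Si](C)(C)C[Mg]Cl; hydrogen peroxide, OO
Why: Cerium-assisted 1,2-addition of the silylmethyl Grignard reagent (a hydroxymethyl anion equivalent) should occur on the convex face of the cis-fused bicycle, anti to the cyclobutane, so the new CH2 is β and the C1 oxygen α (cis to the C6 carbon arm), and Tamao oxidation then replaces silicon by hydroxyl with retention.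

Step 14
Reactants: 26 (1R,2R,5S,6S)-2-(hydroxymethyl)-8-methylidene-5-(propan-2-yl)bicyclo[4.2.0]octan-2-ol
Product: 27 (1R,2R,5S,6S)-2′,2′-dimethyl-8-methylidene-5-(propan-2-yl)spiro[bicyclo[4.2.0]octane-2,4′-[1,3]dioxolane]
Conditions: 2,2-dimethoxypropane, PPTS (cat.), CH2Cl2, rt
Reagents that add atoms: 2,2-dimethoxypropane, COC(C)(C)OC
Why: Acid-catalysed transacetalisation ties the tertiary C1–OH and the primary CH2OH into a dioxolane (acetonide), which protects both through the oxidative and basic steps that follow.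

Step 15
Reactants: 27 (1R,2R,5S,6S)-2′,2′-dimethyl-8-methylidene-5-(propan-2-yl)spiro[bicyclo[4.2.0]octane-2,4′-[1,3]dioxolane]
Product: 28 cyclobutanone: 27 with C8=O in place of C8=CH2 (stereocentres unchanged)
Conditions: O3, CH2Cl2, −78 °C; then PPh3, −78 °C → rt
Reagents that add atoms: ozone, [O-][O+]=O
Why: Ozonolysis of the 1,1-disubstituted exocyclic alkene with reductive work-up gives the cyclobutanone; no other C=C bond is present and the stereocentres are untouched.

Step 16
Reactants: 28 cyclobutanone (8-oxo analogue of 27)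
Product: 29 tert-butyldimethylsilyl enol ether of 28 (C7=C8, OTBS on C8)
Conditions: TBSOTf, Et3N, CH2Cl2, −78 → 0 °C
Reagents that add atoms: tert-butyldimethylsilyl trifluoromethanesulfonate, CC(C)(C)[Si](C)(C)OS(=O)(=O)C(F)(F)F
Why: Soft enolisation/O-silylation (silyl enol ether formation) should occur toward the CH2 group C7, because the alternative double bond at the ring-fusion carbon C6 would be a far more strained cyclobutene, so the C6 configuration is retained.

Step 17
Reactants: 29 tert-butyldimethylsilyl enol ether of 28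
Product: 30 tert-butyldimethylsilyl (5R,6S,7S,8S)-7-formyl-2,2-dimethyl-8-(propan-2-yl)-1,3-dioxaspiro[4.5]decane-6-carboxylate
Conditions: O3, CH2Cl2, −78 °C; then PPh3, −78 °C → rt; crude used directly
Reagents that add atoms: ozone, [O-][O+]=O
Why: Ozonolysis of the electron-rich silyl enol ether cleaves C7=C8 and leaves the two carbons at different oxidation levels, C5–CHO and the C6 silyl ester, still cis on ring B because no bond to C5 or C6 is broken.

Step 18
Reactants: 30 tert-butyldimethylsilyl (5R,6S,7S,8S)-7-formyl-2,2-dimethyl-8-(propan-2-yl)-1,3-dioxaspiro[4.5]decane-6-carboxylate; 5 2-(trimethylsilyl)ethyl (triphenyl-λ5-phosphanylidene)acetate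
Product: 33 (5R,6S,7S,8S)-7-{(1Z)-2-iodo-3-oxo-3-[2-(trimethylsilyl)ethoxy]prop-1-en-1-yl}-2,2-dimethyl-8-(propan-2-yl)-1,3-dioxaspiro[4.5]decane-6-carboxylic acid, via iodo ylide 31 (not isolated), via silyl ester 32 (not isolated)
Conditions: 5, NIS, CH2Cl2, −20 °C; then 30, −20 °C → rt; then 10% aq. citric acid, THF, rt
Reagents that add atoms: N-iodosuccinimide, O=C1CCC(=O)N1I
Why: Wittig olefination with the in situ α-iodo ylide converts C5–CHO into the (Z)-α-iodoacrylate (ester trans to ring B, as with stabilised ylides), C5 being already in its more stable equatorial configuration, and the labile silyl ester is hydrolysed by the mild acid work-up.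

Step 19
Reactants: 33 (5R,6S,7S,8S)-7-{(1Z)-2-iodo-3-oxo-3-[2-(trimethylsilyl)ethoxy]prop-1-en-1-yl}-2,2-dimethyl-8-(propan-2-yl)-1,3-dioxaspiro[4.5]decane-6-carboxylic acid; 7 1,3-dioxo-1,3-dihydro-2H-isoindol-2-yl bromoacetate
Product: 34 2-[(1,3-dioxo-1,3-dihydro-2H-isoindol-2-yl)oxy]-2-oxoethyl ester of 33
Conditions: KHCO3, DMF, 0 °C → rt
Reagents that add atoms: none
Why: SN2 O-alkylation of the carboxylate by the activated α-bromoacetate installs the O-acylglycolic redox-active ester directly; the N-acyloxyphthalimide should not be attacked, because carboxylate is a weaker nucleophile than the N-oxyphthalimide anion it would have to expel.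

Step 20
Reactants: 34 2-[(1,3-dioxo-1,3-dihydro-2H-isoindol-2-yl)oxy]-2-oxoethyl ester of 33
Product: 35 acetonide of 36 (ring C closed; 2-(trimethylsilyl)ethyl ester on Cα)
Conditions: NiCl2·6H2O (20 mol%), 2,2′-bipyridine (20 mol%), AgNO3 (30 mol%), LiCl, DMF, Mg anode/RVC cathode, undivided cell, constant current (about 3 F/mol), rt, substrate added by syringe pump (final about 2 mM)
Reagents that add atoms: none
Why: Proposed new method: the cathode keeps NiCl2·6H2O/2,2′-bipyridine low-valent, zerovalent nickel inserts into the C–I bond of the (Z)-α-iodoacrylate, single-electron reduction of the N-acyloxyphthalimide (by monovalent nickel or at the silver-coated cathode) expels phthalimide anion and CO2 to leave the α-acyloxy radical •CH2–O–C(=O)–C6, and capture of this radical by the alkenylnickel followed by C(sp2)–C(sp3) reductive elimination from trivalent nickel forms the Cα–CH2 bond. The closest known reaction type is the intermolecular nickel-electrocatalytic decarboxylative alkenylation of redox-active esters with alkenyl halides, for which α-oxygenated radicals are among the best partners; new here are the ring closure and the acyloxymethyl radical. Ring C is closed by reductive elimination from an eight-membered oxa-nickelacycle (a metal-templated closure of the seven-membered lactone), not by a 7-endo radical addition. No stereocentre is formed: C5 and C6 are untouched and the alkene geometry follows from retention at Cα (C5 cis to iodine in 34 becomes C5 cis to CH2 in 35, the only geometry ring C can hold, and any E-alkenylnickel can isomerise through its nickel allenoate form). The step needs intramolecular capture to beat 6-exo Giese addition of the radical to Cβ, hydrogen abstraction and intermolecular coupling, which should be secured by the cis C5/C6 arrangement on ring B, by the hindered disubstituted Cβ and the weakly nucleophilic acyloxymethyl radical, and by slow addition at high dilution. The acetonide keeps the C1 oxygens away from the activated ester and the 2-(trimethylsilyl)ethyl ester is inert under the cathodic conditions.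

Step 21
Reactants: 35 acetonide of 36
Product: 36 2-(trimethylsilyl)ethyl (5aR,6S,9R,9aS)-9-hydroxy-9-(hydroxymethyl)-1-oxo-6-(propan-2-yl)-1,3,5a,6,7,8,9,9a-octahydro-2-benzoxepine-4-carboxylate
Conditions: AcOH/H2O (4:1), 40 °C
Reagents that add atoms: none
Why: Acid-catalysed acetal hydrolysis (via the oxocarbenium ion at the acetal carbon) frees the diol without ionising C1, and the lactone and the silylethyl ester should be stable to warm aqueous acetic acid.

Step 22
Reactants: 36 2-(trimethylsilyl)ethyl (5aR,6S,9R,9aS)-9-hydroxy-9-(hydroxymethyl)-1-oxo-6-(propan-2-yl)-1,3,5a,6,7,8,9,9a-octahydro-2-benzoxepine-4-carboxylate; 20 (2E)-2-{[(tert-butyldimethylsilyl)oxy]methyl}-3-[(1R,6R)-3-{[(tert-butyldimethylsilyl)oxy]methyl}-6-(propan-2-yl)cyclohex-2-en-1-yl]prop-2-enoic acid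
Product: 37 bis(tert-butyldimethylsilyl) ether 2-(trimethylsilyl)ethyl ester of the target
Conditions: EDC·HCl, DMAP (10 mol%), CH2Cl2, 0 °C → rt
Reagents that add atoms: none
Why: Steglich esterification (carbodiimide activation with DMAP as acyl-transfer catalyst) should acylate only the primary CH2OH, the tertiary C1–OH being far too hindered, and joins fragments A and B.

Step 23
Reactants: 37 bis(tert-butyldimethylsilyl) ether 2-(trimethylsilyl)ethyl ester of the target
Product: 38 (5aR,6S,9R,9aS)-9-hydroxy-9-({[(2E)-2-(hydroxymethyl)-3-[(1R,6R)-3-(hydroxymethyl)-6-(propan-2-yl)cyclohex-2-en-1-yl]prop-2-enoyl]oxy}methyl)-1-oxo-6-(propan-2-yl)-1,3,5a,6,7,8,9,9a-octahydro-2-benzoxepine-4-carboxylic acid (CNP0361406.3)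
Conditions: TASF, DMF, 0 °C → rt; then cold 0.1 M HCl
Reagents that add atoms: none
Why: Fluoride attacks silicon in the two silyl ethers and in the 2-(trimethylsilyl)ethyl ester, which fragments to ethene and the carboxylate (β-elimination), so all three protecting groups should fall in one nearly neutral operation that does not disturb the two ester links or C6.

**Compound list**

1 | 2-(trimethylsilyl)ethan-1-ol | C[Si](C)(C)CCO | starting material
2 | bromoacetyl bromide | BrCC(Br)=O | starting material
3 | 2-(trimethylsilyl)ethyl bromoacetate | C[Si](C)(C)CCOC(=O)CBr | intermediate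
4 | {2-oxo-2-[2-(trimethylsilyl)ethoxy]ethyl}triphenylphosphonium bromide | C[Si](C)(C)CCOC(=O)C[P+](c1ccccc1)(c1ccccc1)c1ccccc1.[Br-] | intermediate
5 | 2-(trimethylsilyl)ethyl (triphenyl-λ5-phosphanylidene)acetate | C[Si](C)(C)CCOC(=O)C=P(c1ccccc1)(c1ccccc1)c1ccccc1 | intermediate
6 | N-hydroxyphthalimide | ON1C(=O)c2ccccc2C1=O | starting material
7 | 1,3-dioxo-1,3-dihydro-2H-isoindol-2-yl bromoacetate | BrCC(=O)ON1C(=O)c2ccccc2C1=O | intermediate
8 | 3-methylbutanal | CC(C)CC=O | starting material
9 | but-3-en-2-one | CC(=O)C=C | starting material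
10 | (2R)-5-oxo-2-(propan-2-yl)hexanal | CC(C)[C@H](C=O)CCC(C)=O | intermediate
11 | (4R)-4-(propan-2-yl)cyclohex-2-en-1-one, (R)-cryptone | CC(C)[C@H]1CCC(=O)C=C1 | intermediate
12 | bromomagnesium (3R,4R)-3-ethenyl-4-(propan-2-yl)cyclohex-1-en-1-olate | CC(C)[C@H]1CCC(O[Mg]Br)=C[C@@H]1C=C | intermediate
13 | (3R,4R)-3-ethenyl-4-(propan-2-yl)cyclohex-1-en-1-yl trifluoromethanesulfonate (vinyl trans to iPr) | CC(C)[C@H]1CCC(OS(=O)(=O)C(F)(F)F)=C[C@@H]1C=C | intermediate
14 | (3R,4R)-3-formyl-4-(propan-2-yl)cyclohex-1-en-1-yl trifluoromethanesulfonate | CC(C)[C@H]1CCC(OS(=O)(=O)C(F)(F)F)=C[C@@H]1C=O | intermediate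
15 | methyl (triphenyl-λ5-phosphanylidene)acetate | COC(=O)C=P(c1ccccc1)(c1ccccc1)c1ccccc1 | starting material
16 | methyl iodo(triphenyl-λ5-phosphanylidene)acetate | COC(=O)C(I)=P(c1ccccc1)(c1ccccc1)c1ccccc1 | intermediate
17 | methyl (2Z)-2-iodo-3-[(1R,6R)-6-(propan-2-yl)-3-(trifluoromethanesulfonyloxy)cyclohex-2-en-1-yl]prop-2-enoate | CC(C)[C@H]1CCC(OS(=O)(=O)C(F)(F)F)=C[C@@H]1/C=C(\I)C(=O)OC | intermediate
18 | methyl (2E)-2-(hydroxymethyl)-3-[(1R,6R)-3-(hydroxymethyl)-6-(propan-2-yl)cyclohex-2-en-1-yl]prop-2-enoate | CC(C)[C@H]1CCC(CO)=C[C@@H]1/C=C(\CO)C(=O)OC | intermediate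
19 | methyl (2E)-2-{[(tert-butyldimethylsilyl)oxy]methyl}-3-[(1R,6R)-3-{[(tert-butyldimethylsilyl)oxy]methyl}-6-(propan-2-yl)cyclohex-2-en-1-yl]prop-2-enoate | CC(C)[C@H]1CCC(CO[Si](C)(C)C(C)(C)C)=C[C@@H]1/C=C(\CO[Si](C)(C)C(C)(C)C)C(=O)OC | intermediate
20 | (2E)-2-{[(tert-butyldimethylsilyl)oxy]methyl}-3-[(1R,6R)-3-{[(tert-butyldimethylsilyl)oxy]methyl}-6-(propan-2-yl)cyclohex-2-en-1-yl]prop-2-enoic acid (fragment A) | CC(C)[C@H]1CCC(CO[Si](C)(C)C(C)(C)C)=C[C@@H]1/C=C(\CO[Si](C)(C)C(C)(C)C)C(=O)O | intermediate
21 | (2S)-5-oxo-2-(propan-2-yl)hexanal | CC(C)[C@@H](C=O)CCC(C)=O | intermediate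
22 | (4S)-4-(propan-2-yl)cyclohex-2-en-1-one, (S)-cryptone | CC(C)[C@@H]1CCC(=O)C=C1 | intermediate
23 | propadiene (allene) | C=C=C | starting material
24 | (1R,5S,6S)-8-methylidene-5-(propan-2-yl)bicyclo[4.2.0]octan-2-one (cis-fused, cyclobutane anti to iPr) | O=C1CC[C@@H](C(C)C)[C@@H]2CC(=C)[C@H]12 | intermediate
25 | (1R,2R,5S,6S)-2-{[dimethyl(propan-2-yloxy)silyl]methyl}-8-methylidene-5-(propan-2-yl)bicyclo[4.2.0]octan-2-ol | CC(C)O[Si](C)(C)C[C@@]1(O)CC[C@@H](C(C)C)[C@@H]2CC(=C)[C@H]12 | intermediate
26 | (1R,2R,5S,6S)-2-(hydroxymethyl)-8-methylidene-5-(propan-2-yl)bicyclo[4.2.0]octan-2-ol | OC[C@@]1(O)CC[C@@H](C(C)C)[C@@H]2CC(=C)[C@H]12 | intermediate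
27 | (1R,2R,5S,6S)-2′,2′-dimethyl-8-methylidene-5-(propan-2-yl)spiro[bicyclo[4.2.0]octane-2,4′-[1,3]dioxolane] (acetonide of 26) | CC1(C)OC[C@@]2(O1)CC[C@@H](C(C)C)[C@@H]1CC(=C)[C@H]21 | intermediate
28 | cyclobutanone: 27 with C8=O in place of C8=CH2, stereocentres as in 27 | CC1(C)OC[C@@]2(O1)CC[C@@H](C(C)C)[C@@H]1CC(=O)[C@H]21 | intermediate
29 | tert-butyldimethylsilyl enol ether of 28 (C7=C8, OTBS on C8) | CC1(C)OC[C@@]2(O1)CC[C@@H](C(C)C)[C@@H]1C=C(O[Si](C)(C)C(C)(C)C)[C@H]21 | intermediate
30 | tert-butyldimethylsilyl (5R,6S,7S,8S)-7-formyl-2,2-dimethyl-8-(propan-2-yl)-1,3-dioxaspiro[4.5]decane-6-carboxylate (CHO and ester cis, CHO trans to iPr) | CC1(C)OC[C@@]2(O1)CC[C@@H](C(C)C)[C@H](C=O)[C@@H]2C(=O)O[Si](C)(C)C(C)(C)C | intermediate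
31 | 2-(trimethylsilyl)ethyl iodo(triphenyl-λ5-phosphanylidene)acetate | C[Si](C)(C)CCOC(=O)C(I)=P(c1ccccc1)(c1ccccc1)c1ccccc1 | intermediate
32 | tert-butyldimethylsilyl ester of 33 | CC1(C)OC[C@@]2(O1)CC[C@@H](C(C)C)[C@H](/C=C(\I)C(=O)OCC[Si](C)(C)C)[C@@H]2C(=O)O[Si](C)(C)C(C)(C)C | intermediate
33 | (5R,6S,7S,8S)-7-{(1Z)-2-iodo-3-oxo-3-[2-(trimethylsilyl)ethoxy]prop-1-en-1-yl}-2,2-dimethyl-8-(propan-2-yl)-1,3-dioxaspiro[4.5]decane-6-carboxylic acid | CC1(C)OC[C@@]2(O1)CC[C@@H](C(C)C)[C@H](/C=C(\I)C(=O)OCC[Si](C)(C)C)[C@@H]2C(=O)O | intermediate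
34 | 2-[(1,3-dioxo-1,3-dihydro-2H-isoindol-2-yl)oxy]-2-oxoethyl ester of 33 (O-acylglycolic N-acyloxyphthalimide) | CC1(C)OC[C@@]2(O1)CC[C@@H](C(C)C)[C@H](/C=C(\I)C(=O)OCC[Si](C)(C)C)[C@@H]2C(=O)OCC(=O)ON1C(=O)c2ccccc2C1=O | intermediate
35 | acetonide (C9–O/C9–CH2O isopropylidene acetal) of 36 | CC1(C)OC[C@@]2(O1)CC[C@@H](C(C)C)[C@@H]1C=C(C(=O)OCC[Si](C)(C)C)COC(=O)[C@@H]12 | intermediate
36 | 2-(trimethylsilyl)ethyl (5aR,6S,9R,9aS)-9-hydroxy-9-(hydroxymethyl)-1-oxo-6-(propan-2-yl)-1,3,5a,6,7,8,9,9a-octahydro-2-benzoxepine-4-carboxylate (fragment B) | OC[C@@]1(O)CC[C@@H](C(C)C)[C@@H]2C=C(C(=O)OCC[Si](C)(C)C)COC(=O)[C@@H]21 | intermediate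
37 | bis(tert-butyldimethylsilyl) ether, 2-(trimethylsilyl)ethyl ester of the target | CC(C)[C@H]1CCC(CO[Si](C)(C)C(C)(C)C)=C[C@@H]1/C=C(\CO[Si](C)(C)C(C)(C)C)C(=O)OC[C@@]1(O)CC[C@@H](C(C)C)[C@@H]2C=C(C(=O)OCC[Si](C)(C)C)COC(=O)[C@@H]21 | intermediate
38 | (5aR,6S,9R,9aS)-9-hydroxy-9-({[(2E)-2-(hydroxymethyl)-3-[(1R,6R)-3-(hydroxymethyl)-6-(propan-2-yl)cyclohex-2-en-1-yl]prop-2-enoyl]oxy}methyl)-1-oxo-6-(propan-2-yl)-1,3,5a,6,7,8,9,9a-octahydro-2-benzoxepine-4-carboxylic acid (CNP0361406.3) | CC(C)[C@H]1CCC(CO)=C[C@@H]1/C=C(\CO)C(=O)OC[C@@]1(O)CC[C@@H](C(C)C)[C@@H]2C=C(C(=O)O)COC(=O)[C@@H]21 | target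

**Step count and risks**

Total step count: 23 (3 reagent steps, 7 steps for fragment A, 13 steps for fragment B and the endgame).
Longest linear sequence: 13 steps (steps 11–23, from 3-methylbutanal and but-3-en-2-one to the target).

Three steps most likely to fail:

Step 20 (Proposed new method). The acyloxymethyl radical may be lost before nickel captures it within the same molecule: by hydrogen abstraction from the solvent, by 6-exo addition to Cβ of its own acrylate, or by intermolecular coupling; the alkenylnickel may also simply be protonated. The fallback uses known two-electron chemistry and sets out from 33. Alkylation of its carboxylate with tributyl(iodomethyl)stannane (Cs2CO3, DMF) should give the (tributylstannyl)methyl ester F1. Intramolecular Stille coupling of this α-acyloxymethylstannane with the alkenyl iodide (Pd2(dba)3, AsPh3, CuI, DMF, 50 °C, high dilution; retention at Cα) should then close ring C and return to the route at 35.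

Step 12. The photocycloaddition may lose head-to-head regiochemistry or anti facial selectivity, and the β,γ-unsaturated ketone product may react further under irradiation (1,3-acyl shift). The fallback sets out from 22 and uses a symmetric partner that gives a saturated, photostable adduct, the two carbons being told apart later by hindrance instead of by oxidation level.
- Irradiation with (Z)-1,2-dichloroethene should give the cis-fused dichlorocyclobutane ketone F2.
- The CeCl3/(iPrO)Me2SiCH2MgCl addition gives the hydroxy silane F3 (not isolated), and Tamao oxidation the diol F4.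
- 2,2-Dimethoxypropane/PPTS gives the acetonide F5.
- Reductive dechlorination with sodium naphthalenide (NaC10H8, THF, −78 °C) gives the cyclobutene F6.
- Ozonolysis (O3; PPh3) gives the cis dialdehyde F7.
- The iodo ylide 31 should react only at the less hindered C5–CHO (the C6–CHO is neopentylic, next to the spiro centre) to give the iodoacrylate aldehyde F8.
- Pinnick oxidation (NaClO2, NaH2PO4, 2-methylbut-2-ene) of the remaining aldehyde returns to the route at 33.

Step 8. Transfer of the sp3 CH2OH group from tin is slow and must succeed at two sites; protodeiodination or homocoupling of the α-iodoacrylate and double-bond migration in the 1,4-diene at 90 °C may compete. The fallback sets out from 13 and builds both CH2O groups by other bond constructions.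
- Palladium-catalysed methoxycarbonylation of the enol triflate (Pd(OAc)2, 1,3-bis(diphenylphosphino)propane, CO, MeOH, Et3N) gives the methyl ester F9.
- iBu2AlH reduces it to the allylic alcohol F10, and TBSCl/imidazole gives the silyl ether F11.
- Cross-metathesis of the terminal vinyl group of F11 with methyl 2-{[(tert-butyldimethylsilyl)oxy]methyl}prop-2-enoate F12 (made from commercial methyl 2-(hydroxymethyl)acrylate and TBSCl) using second-generation Grubbs catalyst in toluene at 80 °C should form the trisubstituted (E)-acrylate. The trisubstituted ring alkene is inert, and the sequence returns to the route at 19.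

**Further compounds**

F1 | step 20 | (tributylstannyl)methyl ester of 33 | CC1(C)OC[C@@]2(O1)CC[C@@H](C(C)C)[C@H](/C=C(\I)C(=O)OCC[Si](C)(C)C)[C@@H]2C(=O)OC[Sn](CCCC)(CCCC)CCCC
F2 | step 12 | 7,8-dichloro-5-(propan-2-yl)bicyclo[4.2.0]octan-2-one (ring fusion and C5 as in 24; mixture at the two C–Cl centres) | O=C1CC[C@@H](C(C)C)[C@@H]2C(Cl)C(Cl)[C@H]12
F3 | step 12 | 7,8-dichloro analogue of hydroxy silane 25 | CC(C)O[Si](C)(C)C[C@@]1(O)CC[C@@H](C(C)C)[C@@H]2C(Cl)C(Cl)[C@H]12
F4 | step 12 | 7,8-dichloro-2-(hydroxymethyl)-5-(propan-2-yl)bicyclo[4.2.0]octan-2-ol (configuration as in 26) | OC[C@@]1(O)CC[C@@H](C(C)C)[C@@H]2C(Cl)C(Cl)[C@H]12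
F5 | step 12 | acetonide of F4 | CC1(C)OC[C@@]2(O1)CC[C@@H](C(C)C)[C@@H]1C(Cl)C(Cl)[C@H]21
F6 | step 12 | cyclobut-7-ene acetonide (27 with C7=C8 and no exocyclic carbon) | CC1(C)OC[C@@]2(O1)CC[C@@H](C(C)C)[C@@H]1C=C[C@H]21
F7 | step 12 | (5R,6S,7S,8S)-2,2-dimethyl-8-(propan-2-yl)-1,3-dioxaspiro[4.5]decane-6,7-dicarbaldehyde | CC1(C)OC[C@@]2(O1)CC[C@@H](C(C)C)[C@H](C=O)[C@@H]2C=O
F8 | step 12 | 2-(trimethylsilyl)ethyl (2Z)-3-[(5R,6S,7S,8S)-6-formyl-2,2-dimethyl-8-(propan-2-yl)-1,3-dioxaspiro[4.5]decan-7-yl]-2-iodoprop-2-enoate | CC1(C)OC[C@@]2(O1)CC[C@@H](C(C)C)[C@H](/C=C(\I)C(=O)OCC[Si](C)(C)C)[C@@H]2C=O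
F9 | step 8 | methyl (3R,4R)-3-ethenyl-4-(propan-2-yl)cyclohex-1-ene-1-carboxylate | CC(C)[C@H]1CCC(C(=O)OC)=C[C@@H]1C=C
F10 | step 8 | [(3R,4R)-3-ethenyl-4-(propan-2-yl)cyclohex-1-en-1-yl]methanol | CC(C)[C@H]1CCC(CO)=C[C@@H]1C=C
F11 | step 8 | tert-butyldimethylsilyl ether of F10 | CC(C)[C@H]1CCC(CO[Si](C)(C)C(C)(C)C)=C[C@@H]1C=C
F12 | step 8 | methyl 2-{[(tert-butyldimethylsilyl)oxy]methyl}prop-2-enoate | C=C(CO[Si](C)(C)C(C)(C)C)C(=O)OC
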